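## Retrosynthetic overview

1. The target is a mono-ester of an all-trans 2,4-diaryl-cyclobutane-1,3-dicarboxylic acid (aryls cis to each other, carboxyls cis to each other) with (S)-3-(3,4-dihydroxyphenyl)lactic acid. The last disconnections are global O-debenzylation and the ester C–O bond, made by Mitsunobu inversion of natural (R)-danshensu.
2. The diacid core on its own is meso. Its chirality comes only from which carboxyl carries the lactate, so the absolute configuration is fixed by which of two enantiotopic CH2 groups is arylated first.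
3. Both aryl groups are introduced by two sequential amide-directed C(sp3)–H arylations on a cyclobutane whose two carboxyls are differentiated (benzyl ester and directing anilide). The first is ligand-controlled and enantioselective.
4. The all-trans arrangement comes from two epimerisations: the ester carbon after the first arylation, the amide carbon after the second.
5. Ring formation: no carbocycle is built. The cyclobutane is bought as cis-cyclobutane-1,3-dicarboxylic acid, and the only ring formed is the transient bicyclic anhydride 2 in step 1.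

## Assumptions

- Abbreviations: Bn = benzyl; ArF = 2,3,5,6-tetrafluoro-4-(trifluoromethyl)phenyl; HFIP = (CF3)2CHOH.
- L1 = N-[1-(4-benzyl-4,5-dihydro-1,3-oxazol-2-yl)-2,2-dimethylpropyl]acetamide (acetyl-protected aminomethyl-oxazoline ligand, the like diastereomer); steps 3 and 5 use opposite enantiomers. The sense of induction must be established on 8 by chiral HPLC and X-ray.
- Aryl iodide 10 is taken as a catalogue compound (otherwise one iodination from 1,2-bis(benzyloxy)benzene).

## Route

Step 1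
Reactants: 1 cis-cyclobutane-1,3-dicarboxylic acid
Product: 3 cis-3-[(benzyloxy)carbonyl]cyclobutane-1-carboxylic acid, via bicyclic anhydride 2 (not isolated)
Conditions: Ac2O, 140 °C; evaporate; BnOH (1.0 equiv), DMAP (5 mol %), toluene, 80 °C
Reagents that add atoms: benzyl alcohol, OCc1ccccc1
Why: Dehydration of the cis-1,3-diacid to its bridged anhydride followed by DMAP-catalysed anhydride alcoholysis gives exactly one ester and one free acid, and no stereocentre is created because both carbonyls of 2 are equivalent.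

Step 2
Reactants: 3 cis-3-[(benzyloxy)carbonyl]cyclobutane-1-carboxylic acid; 4 2,3,5,6-tetrafluoro-4-(trifluoromethyl)aniline
Product: 6 benzyl cis-3-[(ArF)carbamoyl]cyclobutane-1-carboxylate, via acid chloride 5 (not isolated)
Conditions: (COCl)2, DMF (cat.), CH2Cl2, 0 °C to rt; evaporate; 4, toluene, 110 °C
Reagents that add atoms: oxalyl chloride, O=C(Cl)C(=O)Cl (supplies only the Cl of 5)
Why: Acid chloride formation and N-acylation of the weakly nucleophilic polyfluoroaniline install the acidic N-aryl amide that directs palladium, and the cis relationship is kept because no base is present to enolise the acyl chloride.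

Step 3
Reactants: 6 benzyl cis-3-[(ArF)carbamoyl]cyclobutane-1-carboxylate; 7 1-(benzyloxy)-4-iodobenzene
Product: 8 benzyl (1R,2S,3S)-2-[4-(benzyloxy)phenyl]-3-[(ArF)carbamoyl]cyclobutane-1-carboxylate (all-cis)
Conditions: 7 (2 equiv), Pd(OAc)2 (10 mol %), L1 (20 mol %; the antipode that delivers 8), Ag2CO3 (1.5 equiv), HFIP, 80 °C
Reagents that add atoms: none
Why: This is an amide-directed, ligand-accelerated enantioselective β-C(sp3)–H arylation (concerted metalation–deprotonation to a five-membered palladacycle of divalent palladium, oxidative addition of 7 to tetravalent palladium, reductive elimination), which places the aryl cis to the amide and hence all-cis, while the chiral ligand picks one of the two enantiotopic CH2 groups of achiral 6 and so fixes the absolute sense of the ring.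

Step 4
Reactants: 8 benzyl (1R,2S,3S)-2-[4-(benzyloxy)phenyl]-3-[(ArF)carbamoyl]cyclobutane-1-carboxylate
Product: 9 benzyl (1S,2S,3S)-2-[4-(benzyloxy)phenyl]-3-[(ArF)carbamoyl]cyclobutane-1-carboxylate (ester trans to aryl; amide still cis to aryl)
Conditions: KN(SiMe3)2 (1.5 equiv), THF, −78 to 0 °C; AcOH
Reagents that add atoms: none
Why: In this base-mediated epimerisation the first equivalent of base turns the acidic anilide into its amidate, which shields the amide α-H, and the remainder reversibly enolises only the ester carbon, which settles trans to the neighbouring aryl under thermodynamic control.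

Step 5
Reactants: 9 benzyl (1S,2S,3S)-2-[4-(benzyloxy)phenyl]-3-[(ArF)carbamoyl]cyclobutane-1-carboxylate; 10 1,2-bis(benzyloxy)-4-iodobenzene
Product: 11 benzyl (1R,2S,3R,4R)-2-[4-(benzyloxy)phenyl]-4-[3,4-bis(benzyloxy)phenyl]-3-[(ArF)carbamoyl]cyclobutane-1-carboxylate (amide cis to both aryls; ester trans to both)
Conditions: 10 (3 equiv), Pd(OAc)2 (15 mol %), L1 (30 mol %; enantiomer matched to 9), Ag2CO3 (2 equiv), HFIP, 90 °C
Reagents that add atoms: none
Why: In this second amide-directed C(sp3)–H arylation the only C–H left cis to the amide is on the untouched CH2, so the new aryl enters cis to the amide, therefore cis to the first aryl and trans to the ester, with the antipode of the step 3 ligand matched to this formerly disfavoured methylene.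

Step 6
Reactants: 11 benzyl (1R,2S,3R,4R)-2-[4-(benzyloxy)phenyl]-4-[3,4-bis(benzyloxy)phenyl]-3-[(ArF)carbamoyl]cyclobutane-1-carboxylate
Product: 15 (1S,2S,3R,4R)-4-[3,4-bis(benzyloxy)phenyl]-3-[(benzyloxy)carbonyl]-2-[4-(benzyloxy)phenyl]cyclobutane-1-carboxylic acid, via N-Boc imide 12 (not isolated), via epimerised N-Boc imide 13 (not isolated), via peroxy acid 14 (not isolated)
Conditions: Boc2O, DMAP, MeCN, rt; DBU (0.3 equiv), rt; LiOH, H2O2, THF/H2O, 0 °C; Na2SO3; 1 M HCl
Reagents that add atoms: di-tert-butyl dicarbonate, CC(C)(C)OC(=O)OC(=O)OC(C)(C)C (Boc of 12 and 13 only); hydrogen peroxide, OO (peroxy oxygen of 14, hydroxyl oxygen of 15)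
Why: N-Boc activation makes the anilide a twisted, enolisable imide whose α-carbon, flanked by two cis aryl groups, equilibrates under DBU to the all-trans isomer (thermodynamic epimerisation), after which imide perhydrolysis cleaves the activated acyl–N bond in preference to the hindered benzyl ester and sulfite reduces the peroxy acid.

Step 7
Reactants: 16 sodium (2R)-3-(3,4-dihydroxyphenyl)-2-hydroxypropanoate (sodium danshensu)
Product: 17 benzyl (2R)-3-[3,4-bis(benzyloxy)phenyl]-2-hydroxypropanoate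
Conditions: BnBr (3.3 equiv), K2CO3, DMF, rt, under N2
Reagents that add atoms: benzyl bromide, BrCc1ccccc1 (three benzyl groups)
Why: Williamson O-alkylation of the two phenoxides and the carboxylate leaves the less acidic secondary alcohol free and does not touch the stereocentre.

Step 8
Reactants: 15 (1S,2S,3R,4R)-4-[3,4-bis(benzyloxy)phenyl]-3-[(benzyloxy)carbonyl]-2-[4-(benzyloxy)phenyl]cyclobutane-1-carboxylic acid; 17 benzyl (2R)-3-[3,4-bis(benzyloxy)phenyl]-2-hydroxypropanoate
Product: 18 1-benzyl 3-{(2S)-1-(benzyloxy)-3-[3,4-bis(benzyloxy)phenyl]-1-oxopropan-2-yl} (1R,2R,3S,4S)-2-[4-(benzyloxy)phenyl]-4-[3,4-bis(benzyloxy)phenyl]cyclobutane-1,3-dicarboxylate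
Conditions: PPh3 (1.5 equiv), DIAD (1.5 equiv), THF, 0 °C to rt
Reagents that add atoms: none
Why: In this Mitsunobu esterification the carboxylate displaces the alkoxyphosphonium of the α-hydroxy ester by SN2 with inversion (R to S), and since the cyclobutane acid is never activated its four stereocentres are untouched.

Step 9
Reactants: 18 1-benzyl 3-{(2S)-1-(benzyloxy)-3-[3,4-bis(benzyloxy)phenyl]-1-oxopropan-2-yl} (1R,2R,3S,4S)-2-[4-(benzyloxy)phenyl]-4-[3,4-bis(benzyloxy)phenyl]cyclobutane-1,3-dicarboxylate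
Product: 19 (1R,2R,3S,4S)-3-{[(1S)-1-carboxy-2-(3,4-dihydroxyphenyl)ethoxy]carbonyl}-4-(3,4-dihydroxyphenyl)-2-(4-hydroxyphenyl)cyclobutane-1-carboxylic acid (CNP0270917.2)
Conditions: H2 (1 atm), Pd/C (10 wt % Pd on carbon), THF/MeOH, rt; filter under argon
Reagents that add atoms: none
Why: Heterogeneous hydrogenolysis removes five benzyl ethers and two benzyl esters, the ester linking cyclobutane and lactate is not benzylic and survives, and no stereocentre is affected.

## Compound list

1 | cis-cyclobutane-1,3-dicarboxylic acid | O=C(O)[C@@H]1C[C@H](C(=O)O)C1 | starting material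
2 | 3-oxabicyclo[3.1.1]heptane-2,4-dione | O=C1OC(=O)C2CC1C2 | intermediate (not isolated)
3 | cis-3-[(benzyloxy)carbonyl]cyclobutane-1-carboxylic acid | O=C(OCc1ccccc1)[C@@H]2C[C@H](C(=O)O)C2 | intermediate
4 | 2,3,5,6-tetrafluoro-4-(trifluoromethyl)aniline | Nc1c(F)c(F)c(C(F)(F)F)c(F)c1F | starting material
5 | benzyl cis-3-(chlorocarbonyl)cyclobutane-1-carboxylate | O=C(OCc1ccccc1)[C@@H]2C[C@H](C(=O)Cl)C2 | intermediate (not isolated)
6 | benzyl cis-3-[(ArF)carbamoyl]cyclobutane-1-carboxylate | O=C(OCc1ccccc1)[C@@H]2C[C@H](C(=O)Nc3c(F)c(F)c(C(F)(F)F)c(F)c3F)C2 | intermediate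
7 | 1-(benzyloxy)-4-iodobenzene | Ic1ccc(OCc2ccccc2)cc1 | starting material
8 | benzyl (1R,2S,3S)-2-[4-(benzyloxy)phenyl]-3-[(ArF)carbamoyl]cyclobutane-1-carboxylate (all-cis) | O=C(OCc1ccccc1)[C@H]2[C@@H](c3ccc(OCc4ccccc4)cc3)[C@@H](C(=O)Nc3c(F)c(F)c(C(F)(F)F)c(F)c3F)C2 | intermediate
9 | benzyl (1S,2S,3S)-2-[4-(benzyloxy)phenyl]-3-[(ArF)carbamoyl]cyclobutane-1-carboxylate | O=C(OCc1ccccc1)[C@@H]2[C@@H](c3ccc(OCc4ccccc4)cc3)[C@@H](C(=O)Nc3c(F)c(F)c(C(F)(F)F)c(F)c3F)C2 | intermediate
10 | 1,2-bis(benzyloxy)-4-iodobenzene | Ic1ccc(OCc2ccccc2)c(OCc2ccccc2)c1 | starting material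
11 | benzyl (1R,2S,3R,4R)-2-[4-(benzyloxy)phenyl]-4-[3,4-bis(benzyloxy)phenyl]-3-[(ArF)carbamoyl]cyclobutane-1-carboxylate | O=C(OCc1ccccc1)[C@@H]2[C@@H](c3ccc(OCc4ccccc4)cc3)[C@@H](C(=O)Nc3c(F)c(F)c(C(F)(F)F)c(F)c3F)[C@H]2c1ccc(OCc2ccccc2)c(OCc2ccccc2)c1 | intermediate
12 | benzyl (1R,2S,3R,4R)-2-[4-(benzyloxy)phenyl]-4-[3,4-bis(benzyloxy)phenyl]-3-[(tert-butoxycarbonyl)(ArF)carbamoyl]cyclobutane-1-carboxylate (acyl group cis to both aryls) | O=C(OCc1ccccc1)[C@@H]2[C@@H](c3ccc(OCc4ccccc4)cc3)[C@@H](C(=O)N(C(=O)OC(C)(C)C)c3c(F)c(F)c(C(F)(F)F)c(F)c3F)[C@H]2c1ccc(OCc2ccccc2)c(OCc2ccccc2)c1 | intermediate (not isolated)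
13 | benzyl (1R,2S,3S,4R)-2-[4-(benzyloxy)phenyl]-4-[3,4-bis(benzyloxy)phenyl]-3-[(tert-butoxycarbonyl)(ArF)carbamoyl]cyclobutane-1-carboxylate (all-trans) | O=C(OCc1ccccc1)[C@@H]2[C@@H](c3ccc(OCc4ccccc4)cc3)[C@H](C(=O)N(C(=O)OC(C)(C)C)c3c(F)c(F)c(C(F)(F)F)c(F)c3F)[C@H]2c1ccc(OCc2ccccc2)c(OCc2ccccc2)c1 | intermediate (not isolated)
14 | all-trans 4-[3,4-bis(benzyloxy)phenyl]-3-[(benzyloxy)carbonyl]-2-[4-(benzyloxy)phenyl]cyclobutane-1-carboperoxoic acid (same configuration as 15) | O=C(OCc1ccccc1)[C@@H]2[C@@H](c3ccc(OCc4ccccc4)cc3)[C@H](C(=O)OO)[C@H]2c1ccc(OCc2ccccc2)c(OCc2ccccc2)c1 | intermediate (not isolated)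
15 | (1S,2S,3R,4R)-4-[3,4-bis(benzyloxy)phenyl]-3-[(benzyloxy)carbonyl]-2-[4-(benzyloxy)phenyl]cyclobutane-1-carboxylic acid (all-trans) | O=C(OCc1ccccc1)[C@@H]2[C@@H](c3ccc(OCc4ccccc4)cc3)[C@H](C(=O)O)[C@H]2c1ccc(OCc2ccccc2)c(OCc2ccccc2)c1 | intermediate
16 | sodium (2R)-3-(3,4-dihydroxyphenyl)-2-hydroxypropanoate | O[C@H](Cc1ccc(O)c(O)c1)C(=O)[O-].[Na+] | starting material
17 | benzyl (2R)-3-[3,4-bis(benzyloxy)phenyl]-2-hydroxypropanoate | O[C@H](Cc1ccc(OCc2ccccc2)c(OCc2ccccc2)c1)C(=O)OCc1ccccc1 | intermediate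
18 | 1-benzyl 3-{(2S)-1-(benzyloxy)-3-[3,4-bis(benzyloxy)phenyl]-1-oxopropan-2-yl} (1R,2R,3S,4S)-2-[4-(benzyloxy)phenyl]-4-[3,4-bis(benzyloxy)phenyl]cyclobutane-1,3-dicarboxylate | O=C(OCc1ccccc1)[C@@H]2[C@@H](c3ccc(OCc4ccccc4)cc3)[C@H](C(=O)O[C@@H](Cc3ccc(OCc4ccccc4)c(OCc4ccccc4)c3)C(=O)OCc3ccccc3)[C@H]2c1ccc(OCc2ccccc2)c(OCc2ccccc2)c1 | intermediate
19 | (1R,2R,3S,4S)-3-{[(1S)-1-carboxy-2-(3,4-dihydroxyphenyl)ethoxy]carbonyl}-4-(3,4-dihydroxyphenyl)-2-(4-hydroxyphenyl)cyclobutane-1-carboxylic acid | O=C(O)[C@@H]1[C@@H](c2ccc(O)cc2)[C@H](C(=O)O[C@@H](Cc2ccc(O)c(O)c2)C(=O)O)[C@H]1c1ccc(O)c(O)c1 | target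

## Step count and risks

Total step count: 9. Longest linear sequence: 8 steps (steps 1–6, 8, 9 from compound 1); step 7 is the one-step side branch.

The three steps most likely to fail are 3, 5 and 6.

Step 3 (enantioselective first arylation). The weakly coordinating anilide may give low conversion on this cis-ester substrate, or the ligand may give insufficient ee. The fallback replaces catalyst control by resolution. It sets out from 6: the same arylation with 7 is run with an achiral accelerating ligand (Pd(OAc)2, N-acetylglycine, Ag2CO3, HFIP, 90 °C), and the racemate is separated by preparative chiral SFC. The wanted enantiomer is 8, where the route resumes. The unwanted antipode benzyl (1S,2R,3R)-2-[4-(benzyloxy)phenyl]-3-[(ArF)carbamoyl]cyclobutane-1-carboxylate F1 is set aside.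

Step 5 (second arylation at the hindered methylene). Oxidative addition of the aryl iodide to a crowded palladacycle may stall. The fallback changes the coupling manifold from aryl iodide with tetravalent palladium to arylboron with a divalent/zerovalent palladium cycle. It sets out from 9. Iodide 10 is first converted by Miyaura borylation (bis(pinacolato)diboron, [1,1'-bis(diphenylphosphino)ferrocene]dichloropalladium PdCl2(dppf), KOAc, dioxane, 80 °C) into 2-[3,4-bis(benzyloxy)phenyl]-4,4,5,5-tetramethyl-1,3,2-dioxaborolane F2. F2 is then cross-coupled with 9 (Pd(OAc)2, the matched L1 enantiomer as in step 5, Ag2CO3, benzoquinone, tert-amyl alcohol, 70 °C), so that transmetalation replaces the demanding oxidative addition. The product is 11, where the route resumes.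

Step 6 (activation, epimerisation and cleavage in one pot). Boc transfer to a nitrogen next to a cis,cis-flanked acyl group may be slow, and DBU may divert the activated imide through a ketene. The fallback epimerises before activation. It sets out from 11: LiOtBu (3 equiv) in toluene at 60 °C equilibrates the amide carbon at the amidate stage to the all-trans anilide benzyl (1R,2S,3S,4R)-2-[4-(benzyloxy)phenyl]-4-[3,4-bis(benzyloxy)phenyl]-3-[(ArF)carbamoyl]cyclobutane-1-carboxylate F3. The now unhindered amide is then treated with Boc2O/DMAP and gives 13 directly, where the route resumes with LiOH/H2O2 as in step 6.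

## Further compounds

F1 | step 3 | benzyl (1S,2R,3R)-2-[4-(benzyloxy)phenyl]-3-[(ArF)carbamoyl]cyclobutane-1-carboxylate (enantiomer of 8) | O=C(OCc1ccccc1)[C@@H]2[C@H](c3ccc(OCc4ccccc4)cc3)[C@H](C(=O)Nc3c(F)c(F)c(C(F)(F)F)c(F)c3F)C2
F2 | step 5 | 2-[3,4-bis(benzyloxy)phenyl]-4,4,5,5-tetramethyl-1,3,2-dioxaborolane | CC1(C)OB(c2ccc(OCc3ccccc3)c(OCc3ccccc3)c2)OC1(C)C
F3 | step 6 | benzyl (1R,2S,3S,4R)-2-[4-(benzyloxy)phenyl]-4-[3,4-bis(benzyloxy)phenyl]-3-[(ArF)carbamoyl]cyclobutane-1-carboxylate (all-trans) | O=C(OCc1ccccc1)[C@@H]2[C@@H](c3ccc(OCc4ccccc4)cc3)[C@H](C(=O)Nc3c(F)c(F)c(C(F)(F)F)c(F)c3F)[C@H]2c1ccc(OCc2ccccc2)c(OCc2ccccc2)c1
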